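**Plan**

- Retrosynthesis first cuts the two acyl C–O bonds (C8 tiglate, C9 senecioate) and the C11=C12 alkene (from a C11 tertiary alcohol). The C4–H bond is traced to a C3=C4 enone, and the C8 and C9 carbinols to a C8 ketone and a C9 ketal.
- The feature that allows the key step is the cis-decalin (ring A = C1–C5, C10; ring B = C5–C10) in which a C8 carbonyl and a C3=C4 alkene flank the quaternary C5. This δ,ε-unsaturated ketone is the [3,3] isomer of a 2-alkenylbicyclo[2.2.2]oct-5-en-2-ol, so cutting C5–C6 and re-joining C3–C8 gives that bicycle.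
- The bicycle is cut at C7–C8 (alkenyl anion plus ketone) and at C1–C10 and C2–C3 (Diels–Alder of vinyl acetate with the quinone monoketal of 2-methoxy-4,5-dimethylphenol, which supplies C8=O and the C9 ketal).
- Forward: the Diels–Alder reaction builds the bicyclo[2.2.2]octenone, whose cyclohexene becomes ring A. Alkenyl addition and the anionic oxy-Cope rearrangement then close ring B, after which the oxygens at C8, C9 and C2 are adjusted, C4 is reduced and the esters are attached.
- Stereochemistry: C2, C3 and C10 come from the ortho/endo Diels–Alder reaction in relative terms and from a lipase resolution in absolute terms. C5 and the cis fusion come from the geometry of the [3,3] shift, C7 from equilibration, C8 and C9 from hydride attack on the convex face, and C4 from axial protonation in a dissolving-metal reduction.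

Key step: step 9

**Remarks**

- Numbering: target (eremophilane) numbering is used in the text: C11–C13 on C7, C14 on C5, C15 on C4; β is the face of the C5 methyl group. Bicyclic intermediates are named with bicyclo[2.2.2]octene numbering, whose C1, C2, C3, C4, C5, C6, C7, C8 are target C3, C8, C9, C10, C5, C4, C2, C1.
- Assumption: the lipase of step 5 is taken to follow the usual size rule for secondary alcohols and to acylate the (7R)-alcohol faster. If the preference is the reverse, the acetate fraction is methanolysed as in step 4 and gives the same alcohol 8.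

**Route**

Step 1
Reactants: 1 3,4-dimethylphenol
Product: 2 2-bromo-4,5-dimethylphenol
Conditions: NBS, MeCN, 0 °C
Reagents that add atoms: N-bromosuccinimide, O=C1CCC(=O)N1Br
Why: Electrophilic aromatic bromination of a phenol whose para position is blocked goes ortho, and of the two ortho sites the one not flanked by the C3 methyl group reacts.

Step 2
Reactants: 2 2-bromo-4,5-dimethylphenol
Product: 3 2-methoxy-4,5-dimethylphenol
Conditions: NaOMe, CuBr (cat.), MeOH/DMF, 110 °C; aq. HCl work-up
Reagents that add atoms: sodium methoxide, [Na+].[O-]C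
Why: Copper-catalysed Ullmann-type methoxylation of an aryl bromide is a standard route from 2-bromophenols to guaiacols and tolerates the free phenoxide.

Step 3
Reactants: 3 2-methoxy-4,5-dimethylphenol; 4 vinyl acetate
Product: 6 rac-(1S,4S,7S)-7-acetoxy-3,3-dimethoxy-5,6-dimethylbicyclo[2.2.2]oct-5-en-2-one, via masked o-benzoquinone 5 (not isolated)
Conditions: PhI(OAc)2, MeOH, 4 (excess), slow addition of 3, rt → 50 °C
Reagents that add atoms: methanol, CO
Why: Oxidative dearomatisation of the guaiacol by PhI(OAc)2 in methanol gives the masked o-benzoquinone 5, which is trapped at once in a Diels–Alder reaction with the electron-rich dienophile 4; the oxygen-bearing carbon bonds to the diene terminus next to the carbonyl (ortho) and the acetoxy group takes the endo position syn to the new alkene bridge, which sets C2, C3 and C10 in relative terms.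

Step 4
Reactants: 6 rac-(1S,4S,7S)-7-acetoxy-3,3-dimethoxy-5,6-dimethylbicyclo[2.2.2]oct-5-en-2-one
Product: 7 rac-(1S,4S,7S)-7-hydroxy-3,3-dimethoxy-5,6-dimethylbicyclo[2.2.2]oct-5-en-2-one
Conditions: K2CO3 (cat.), MeOH, 0 °C
Reagents that add atoms: none
Why: Base-catalysed transesterification removes the acetate and is run cold and briefly because the product is a β-hydroxy ketone that could retro-aldolise.

Step 5
Reactants: 7 rac-(1S,4S,7S)-7-hydroxy-3,3-dimethoxy-5,6-dimethylbicyclo[2.2.2]oct-5-en-2-one; 4 vinyl acetate (acyl donor)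
Product: 8 (1S,4S,7S)-7-hydroxy-3,3-dimethoxy-5,6-dimethylbicyclo[2.2.2]oct-5-en-2-one
Conditions: Burkholderia cepacia lipase (immobilised), 4 (3 equiv), t-BuOMe, 30 °C, stopped shortly after half conversion
Reagents that add atoms: none
Why: Lipase-catalysed kinetic resolution by irreversible transesterification should acylate the (7R)-alcohol faster (bridgehead side large, CH2 side medium), so that past half conversion the unreacted (7S)-alcohol 8 remains in high enantiomeric purity and fixes the absolute configuration of the route.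

Step 6
Reactants: 8 (1S,4S,7S)-7-hydroxy-3,3-dimethoxy-5,6-dimethylbicyclo[2.2.2]oct-5-en-2-one
Product: 9 (1S,4S,7S)-7-(tert-butyldiphenylsilyloxy)-3,3-dimethoxy-5,6-dimethylbicyclo[2.2.2]oct-5-en-2-one
Conditions: TBDPSCl, imidazole, DMF, rt
Reagents that add atoms: tert-butyl(chloro)diphenylsilane, CC(C)(C)[Si](Cl)(c1ccccc1)c1ccccc1
Why: Standard silylation of a secondary alcohol; the tert-butyldiphenylsilyl ether is chosen because it withstands KH, hydrides and the aqueous acid of step 12 and blocks the retro-aldol pathway.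

Step 7
Reactants: 10 3-hydroxy-3-methylbutan-2-one
Product: 11 (E)-N'-(3-hydroxy-3-methylbutan-2-ylidene)-2,4,6-triisopropylbenzenesulfonohydrazide
Conditions: 2,4,6-triisopropylbenzenesulfonohydrazide, MeOH, HCl (cat.), rt
Reagents that add atoms: 2,4,6-triisopropylbenzenesulfonohydrazide, CC(C)c1cc(C(C)C)c(S(=O)(=O)NN)c(C(C)C)c1
Why: Condensation of the methyl ketone with the sulfonyl hydrazide gives the hydrazone needed for a Shapiro reaction, and since only the methyl group carries α-hydrogens the later alkenyl anion is regiodefined.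

Step 8
Reactants: 11 (E)-N'-(3-hydroxy-3-methylbutan-2-ylidene)-2,4,6-triisopropylbenzenesulfonohydrazide; 9 (1S,4S,7S)-7-(tert-butyldiphenylsilyloxy)-3,3-dimethoxy-5,6-dimethylbicyclo[2.2.2]oct-5-en-2-one
Product: 14 (1S,2S,4S,7S)-7-(tert-butyldiphenylsilyloxy)-2-(3-hydroxy-3-methylbut-1-en-2-yl)-3,3-dimethoxy-5,6-dimethylbicyclo[2.2.2]oct-5-en-2-ol, via dilithio alkenyl species 12 (not isolated), via alkenylcerium dichloride 13 (not isolated)
Conditions: 11 (2.5 equiv), n-BuLi (3 equiv per 11), THF, −78 → 0 °C; CeCl3, −78 °C; 9, −78 → −40 °C; aq. NH4Cl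
Reagents that add atoms: none
Why: The Shapiro reaction (base for NH, OH and the methyl CH, then loss of sulfinate and N2) gives alkenyl anion 12, whose side-chain oxygen is a lithium alkoxide and so cannot be lost by β-elimination; its cerium derivative 13 adds 1,2 to the hindered, non-enolisable ketone from the face of the dimethyl-substituted alkene bridge, because the ethano bridge shields the other face with its exo hydrogens, and this places the alkenyl group syn to C4=C5 at the new carbinol centre C8.

Step 9
Reactants: 14 (1S,2S,4S,7S)-7-(tert-butyldiphenylsilyloxy)-2-(3-hydroxy-3-methylbut-1-en-2-yl)-3,3-dimethoxy-5,6-dimethylbicyclo[2.2.2]oct-5-en-2-ol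
Product: 17 2β-(tert-butyldiphenylsilyloxy)-11-hydroxy-9,9-dimethoxy-10βH-eremophil-3-en-8-one as the pair of C7 epimers, via dipotassium dialkoxide 15 (not isolated), via dipotassium enolate alkoxide 16 (not isolated)
Conditions: KH, 18-crown-6, THF, 0 °C → rt; AcOH (excess), −78 °C
Reagents that add atoms: none
Why: KH with 18-crown-6 turns both hydroxyls into potassium alkoxides (15), and the C8 oxyanion drives a concerted [3,3] sigmatropic shift of the C6=C7–C8–C3–C4=C5 unit through the boat-like transition state imposed by the bicycle, breaking C3–C8 and forming C5–C6 to give enolate 16; the closest known reaction type is the anionic oxy-Cope rearrangement of 2-alkenylbicyclo[2.2.2]oct-5-en-2-ols derived from masked o-benzoquinone adducts, which is known to give cis-decalins. Ring B (C5–C10) is closed by the sigmatropic C5–C6 bond formation itself, a six-centre pericyclic ring expansion in which the bicycle is opened at C3–C8 and re-closed onto C5, while the former cyclohexene survives as ring A with its double bond moved to C3=C4. C5 is controlled by the bicyclic tether, because C6 hangs from the C8–C9 bridge and can reach C5 only on the face of that bridge, so C6 and C9 end up cis on ring A and the C5 methyl is cis to H10, while C10 and C2 are carried over unchanged. C7 arises only on protonation of the enolate and is not controlled here (it is adjusted in step 10). The step needs the alkenyl group syn to the C4=C5 bridge, which the face-selective addition of step 8 secures, and it is made irreversible by strain release and enolate formation. The side-chain oxygen is left as the alkoxide on purpose, since it cannot be expelled from the enolate as a silyloxy group could, and the cold acetic acid quench protonates alkoxide and enolate together so that the β-hydroxy ketone never meets base and cannot retro-aldolise.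

Step 10
Reactants: 17 2β-(tert-butyldiphenylsilyloxy)-11-hydroxy-9,9-dimethoxy-10βH-eremophil-3-en-8-one (C7 epimers)
Product: 19 2β-(tert-butyldiphenylsilyloxy)-9,9-dimethoxy-11-(triethylsilyloxy)-7αH,10βH-eremophil-3-en-8-one, via triethylsilyl ether epimer mixture 18 (not isolated)
Conditions: TESOTf, 2,6-lutidine, CH2Cl2, −78 → 0 °C; then DBU, toluene, rt
Reagents that add atoms: triethylsilyl trifluoromethanesulfonate, CC[Si](CC)(CC)OS(=O)(=O)C(F)(F)F
Why: Silylation of the tertiary hydroxyl removes the retro-aldol pathway, after which DBU epimerises the α-carbon C7 through the enol form under thermodynamic control, which should favour the 7β epimer because its ring B chair carries the bulky side chain equatorially and avoids a 1,3-diaxial contact between the C5 methyl and a C9 methoxy group.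

Step 11
Reactants: 19 2β-(tert-butyldiphenylsilyloxy)-9,9-dimethoxy-11-(triethylsilyloxy)-7αH,10βH-eremophil-3-en-8-one
Product: 20 2β-(tert-butyldiphenylsilyloxy)-9,9-dimethoxy-11-(triethylsilyloxy)-7αH,10βH-eremophil-3-en-8α-ol
Conditions: NaBH4, MeOH, −20 → 0 °C
Reagents that add atoms: none
Why: Borohydride reduction of the activated α,α-dimethoxy ketone should give the equatorial 8α-alcohol, because with the C7 side chain equatorial the hydride adds axially from the convex β face and anti to the axial C9 methoxy group (Felkin–Anh and torsional control).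

Step 12
Reactants: 20 2β-(tert-butyldiphenylsilyloxy)-9,9-dimethoxy-11-(triethylsilyloxy)-7αH,10βH-eremophil-3-en-8α-ol
Product: 21 2β-(tert-butyldiphenylsilyloxy)-8α,11-dihydroxy-7αH,10βH-eremophil-3-en-9-one
Conditions: 1 M aq. HCl, THF, rt
Reagents that add atoms: water, O
Why: Acid-catalysed hydrolysis cleaves the dimethyl ketal, which is no longer next to a carbonyl, and the tertiary triethylsilyl ether, while the tert-butyldiphenylsilyl ether survives and keeps the allylic C2 oxygen from ionising; the cis ring fusion next to the new ketone should hold because the trans isomer would force the C7 side chain and the C5 methyl into a 1,3-diaxial relation.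

Step 13
Reactants: 21 2β-(tert-butyldiphenylsilyloxy)-8α,11-dihydroxy-7αH,10βH-eremophil-3-en-9-one
Product: 22 2β-(tert-butyldiphenylsilyloxy)-7αH,10βH-eremophil-3-ene-8α,9α,11-triol
Conditions: LiBH(s-Bu)3 (L-Selectride, excess), THF, −78 °C; aq. NH4Cl
Reagents that add atoms: none
Why: A bulky trialkylborohydride attacks cyclohexanones along the equatorial trajectory, which here is also the convex β face since the α face lies under ring A, so the axial 9α-alcohol cis to the 8α-hydroxyl should result.

Step 14
Reactants: 22 2β-(tert-butyldiphenylsilyloxy)-7αH,10βH-eremophil-3-ene-8α,9α,11-triol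
Product: 23 7αH,10βH-eremophil-3-ene-2β,8α,9α,11-tetraol
Conditions: Bu4NF, THF, rt
Reagents that add atoms: none
Why: Fluoride-mediated cleavage of the silyl ether is a standard desilylation and touches nothing else in the molecule.

Step 15
Reactants: 23 7αH,10βH-eremophil-3-ene-2β,8α,9α,11-tetraol
Product: 24 8α,9α,11-trihydroxy-7αH,10βH-eremophil-3-en-2-one
Conditions: MnO2, EtOAc, rt
Reagents that add atoms: none
Why: MnO2 oxidises allylic alcohols selectively, so only the C2 hydroxyl is converted and the saturated secondary and tertiary hydroxyls remain.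

Step 16
Reactants: 24 8α,9α,11-trihydroxy-7αH,10βH-eremophil-3-en-2-one
Product: 25 8α,9α,11-trihydroxy-4β-methyl-7αH,10βH-eremophilan-2-one
Conditions: Li, NH3/THF, −78 °C; NH4Cl
Reagents that add atoms: none
Why: In this dissolving-metal (Birch-type) conjugate reduction the β-carbanion at C4 is protonated axially on a ring A chair locked by the equatorial C7 side chain, that is from the α face anti to the axial C5 methyl, over which the 9α-hydroxyl lies as an internal proton donor, so the C4 methyl should become equatorial and cis to the C5 methyl (4S), and the enolate gives the ketone on quench.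

Step 17
Reactants: 25 8α,9α,11-trihydroxy-4β-methyl-7αH,10βH-eremophilan-2-one
Product: 26 9α,11-dihydroxy-8α-tigloyloxy-7αH,10βH-eremophilan-2-one
Conditions: tigloyl chloride (1.1 equiv), pyridine, DMAP (cat.), CH2Cl2, −20 °C
Reagents that add atoms: (E)-2-methylbut-2-enoyl chloride, C/C=C(\C)C(Cl)=O
Why: DMAP-catalysed acylation at low temperature should distinguish the equatorial 8α-hydroxyl from the axial 9α-hydroxyl, which points into the concave face, and from the tertiary hydroxyl.

Step 18
Reactants: 26 9α,11-dihydroxy-8α-tigloyloxy-7αH,10βH-eremophilan-2-one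
Product: 27 11-hydroxy-9α-senecioyloxy-8α-tigloyloxy-7αH,10βH-eremophilan-2-one
Conditions: 3-methylbut-2-enoyl chloride (excess), pyridine, DMAP, CH2Cl2, 0 °C → rt
Reagents that add atoms: 3-methylbut-2-enoyl chloride, CC(C)=CC(Cl)=O
Why: Forced DMAP-catalysed acylation esterifies the remaining secondary hydroxyl, with pyridine in place of a trialkylamine to limit vinylketene formation and deconjugation of the senecioyl group, while the tertiary hydroxyl is too hindered to react.

Step 19
Reactants: 27 11-hydroxy-9α-senecioyloxy-8α-tigloyloxy-7αH,10βH-eremophilan-2-one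
Product: 28 9α-senecioyloxy-8α-tigloyloxy-7αH,10βH-eremophil-11-en-2-one, (4S,5R,7R,8R,9S,10S), CNP0181050.1
Conditions: Et3N(+)SO2N(−)CO2Me (Burgess reagent), toluene, 50 °C
Reagents that add atoms: none
Why: Burgess dehydration of the tertiary alcohol proceeds by syn elimination of its sulfamate, and loss of one of the six methyl hydrogens gives the isopropenyl group, whereas elimination toward C7 would create an isopropylidene group with severe allylic strain against the equatorial C8 ester.

**Compound list**

1 | 3,4-dimethylphenol | Cc1ccc(O)cc1C | starting material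
2 | 2-bromo-4,5-dimethylphenol | Cc1cc(O)c(Br)cc1C | intermediate
3 | 2-methoxy-4,5-dimethylphenol | COc1cc(C)c(C)cc1O | intermediate
4 | vinyl acetate | C=COC(C)=O | starting material
5 | 6,6-dimethoxy-3,4-dimethylcyclohexa-2,4-dien-1-one (masked o-benzoquinone) | COC1(OC)C=C(C)C(C)=CC1=O | intermediate
6 | rac-(1S,4S,7S)-7-acetoxy-3,3-dimethoxy-5,6-dimethylbicyclo[2.2.2]oct-5-en-2-one (acetoxy syn to the alkene bridge; racemate, one enantiomer drawn) | O=C1[C@H]2C(C)=C(C)[C@H](C[C@@H]2OC(C)=O)C1(OC)OC | intermediate
7 | rac-(1S,4S,7S)-7-hydroxy-3,3-dimethoxy-5,6-dimethylbicyclo[2.2.2]oct-5-en-2-one (racemate, one enantiomer drawn) | O=C1[C@H]2C(C)=C(C)[C@H](C[C@@H]2O)C1(OC)OC | intermediate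
8 | (1S,4S,7S)-7-hydroxy-3,3-dimethoxy-5,6-dimethylbicyclo[2.2.2]oct-5-en-2-one | O=C1[C@H]2C(C)=C(C)[C@H](C[C@@H]2O)C1(OC)OC | intermediate
9 | (1S,4S,7S)-7-(tert-butyldiphenylsilyloxy)-3,3-dimethoxy-5,6-dimethylbicyclo[2.2.2]oct-5-en-2-one | O=C1[C@H]2C(C)=C(C)[C@H](C[C@@H]2O[Si](c3ccccc3)(c3ccccc3)C(C)(C)C)C1(OC)OC | intermediate
10 | 3-hydroxy-3-methylbutan-2-one | CC(=O)C(C)(C)O | starting material
11 | (E)-N'-(3-hydroxy-3-methylbutan-2-ylidene)-2,4,6-triisopropylbenzenesulfonohydrazide | C/C(=N\NS(=O)(=O)c1c(C(C)C)cc(C(C)C)cc1C(C)C)C(C)(C)O | intermediate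
12 | lithium 3-lithio-2-methylbut-3-en-2-olate (dilithio alkenyl species) | [Li]OC(C)(C)C([Li])=C | intermediate
13 | dichloro[3-(lithiooxy)-3-methylbut-1-en-2-yl]cerium | [Li]OC(C)(C)C(=C)[Ce](Cl)Cl | intermediate
14 | (1S,2S,4S,7S)-7-(tert-butyldiphenylsilyloxy)-2-(3-hydroxy-3-methylbut-1-en-2-yl)-3,3-dimethoxy-5,6-dimethylbicyclo[2.2.2]oct-5-en-2-ol (alkenyl group syn to the alkene bridge) | C=C(C(C)(C)O)[C@@]1(O)[C@H]2C(C)=C(C)[C@H](C[C@@H]2O[Si](c3ccccc3)(c3ccccc3)C(C)(C)C)C1(OC)OC | intermediate
15 | dipotassium dialkoxide of 14 | C=C(C(C)(C)[O-])[C@@]1([O-])[C@H]2C(C)=C(C)[C@H](C[C@@H]2O[Si](c3ccccc3)(c3ccccc3)C(C)(C)C)C1(OC)OC.[K+].[K+] | intermediate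
16 | dipotassium C7=C8 enolate and C11 alkoxide of the cis-decalin | CC(C)([O-])C=1C[C@@]2(C)[C@H](C[C@H](O[Si](c3ccccc3)(c3ccccc3)C(C)(C)C)C=C2C)C(OC)(OC)C=1[O-].[K+].[K+] | intermediate
17 | 2β-(tert-butyldiphenylsilyloxy)-11-hydroxy-9,9-dimethoxy-10βH-eremophil-3-en-8-one (both C7 epimers; C7 left unspecified) | CC(C)(O)C1C[C@@]2(C)[C@H](C[C@H](O[Si](c3ccccc3)(c3ccccc3)C(C)(C)C)C=C2C)C(OC)(OC)C1=O | intermediate
18 | 2β-(tert-butyldiphenylsilyloxy)-9,9-dimethoxy-11-(triethylsilyloxy)-10βH-eremophil-3-en-8-one (both C7 epimers; C7 left unspecified) | CC(C)(O[Si](CC)(CC)CC)C1C[C@@]2(C)[C@H](C[C@H](O[Si](c3ccccc3)(c3ccccc3)C(C)(C)C)C=C2C)C(OC)(OC)C1=O | intermediate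
19 | 2β-(tert-butyldiphenylsilyloxy)-9,9-dimethoxy-11-(triethylsilyloxy)-7αH,10βH-eremophil-3-en-8-one (side chain β) | CC(C)(O[Si](CC)(CC)CC)[C@H]1C[C@@]2(C)[C@H](C[C@H](O[Si](c3ccccc3)(c3ccccc3)C(C)(C)C)C=C2C)C(OC)(OC)C1=O | intermediate
20 | 2β-(tert-butyldiphenylsilyloxy)-9,9-dimethoxy-11-(triethylsilyloxy)-7αH,10βH-eremophil-3-en-8α-ol | CC(C)(O[Si](CC)(CC)CC)[C@H]1C[C@@]2(C)[C@H](C[C@H](O[Si](c3ccccc3)(c3ccccc3)C(C)(C)C)C=C2C)C(OC)(OC)[C@@H]1O | intermediate
21 | 2β-(tert-butyldiphenylsilyloxy)-8α,11-dihydroxy-7αH,10βH-eremophil-3-en-9-one | CC(C)(O)[C@H]1C[C@@]2(C)[C@H](C[C@H](O[Si](c3ccccc3)(c3ccccc3)C(C)(C)C)C=C2C)C(=O)[C@@H]1O | intermediate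
22 | 2β-(tert-butyldiphenylsilyloxy)-7αH,10βH-eremophil-3-ene-8α,9α,11-triol | CC(C)(O)[C@H]1C[C@@]2(C)[C@H](C[C@H](O[Si](c3ccccc3)(c3ccccc3)C(C)(C)C)C=C2C)[C@H](O)[C@@H]1O | intermediate
23 | 7αH,10βH-eremophil-3-ene-2β,8α,9α,11-tetraol | CC(C)(O)[C@H]1C[C@@]2(C)[C@H](C[C@H](O)C=C2C)[C@H](O)[C@@H]1O | intermediate
24 | 8α,9α,11-trihydroxy-7αH,10βH-eremophil-3-en-2-one | CC(C)(O)[C@H]1C[C@@]2(C)[C@H](CC(=O)C=C2C)[C@H](O)[C@@H]1O | intermediate
25 | 8α,9α,11-trihydroxy-4β-methyl-7αH,10βH-eremophilan-2-one | CC(C)(O)[C@H]1C[C@@]2(C)[C@H](CC(=O)C[C@@H]2C)[C@H](O)[C@@H]1O | intermediate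
26 | 9α,11-dihydroxy-8α-tigloyloxy-7αH,10βH-eremophilan-2-one | CC(C)(O)[C@H]1C[C@@]2(C)[C@H](CC(=O)C[C@@H]2C)[C@H](O)[C@@H]1OC(=O)/C(C)=C/C | intermediate
27 | 11-hydroxy-9α-senecioyloxy-8α-tigloyloxy-7αH,10βH-eremophilan-2-one | CC(C)(O)[C@H]1C[C@@]2(C)[C@H](CC(=O)C[C@@H]2C)[C@H](OC(=O)C=C(C)C)[C@@H]1OC(=O)/C(C)=C/C | intermediate
28 | 9α-senecioyloxy-8α-tigloyloxy-7αH,10βH-eremophil-11-en-2-one, (4S,5R,7R,8R,9S,10S) | C=C(C)[C@H]1C[C@@]2(C)[C@H](CC(=O)C[C@@H]2C)[C@H](OC(=O)C=C(C)C)[C@@H]1OC(=O)/C(C)=C/C | target

**Step count and risks**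

Total: 19 steps. Longest linear sequence: 18 steps (steps 1–6 and 8–19); step 7 is a one-step side branch.

The three steps most likely to fail:

1. Step 10 (C7 epimerisation). The equilibrium may not favour the 7β epimer strongly enough, and the enolisation it requires may instead expel triethylsilanolate from C11 by β-elimination. The fallback sets out from the unequilibrated silyl ether 18 and returns at 20. Soft enolisation with TMSOTf/Et3N gives the trimethylsilyl enol ether F1 (C7 is the only enolisable position). Saegusa–Ito oxidation with Pd(OAc)2 gives the 6-en-8-one F2. Luche reduction (NaBH4, CeCl3, MeOH, −78 °C) delivers hydride to the convex face and gives the 8α-allylic alcohol F3. Hydroxyl-directed hydrogenation with [Ir(cod)(PCy3)(py)]PF6 and H2 in CH2Cl2 then adds hydrogen to C6=C7 from the face of the 8α-hydroxyl, which places H7 α and gives 20 without any equilibration.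

2. Step 16 (enone reduction). Protonation at C4 may lack facial selectivity if ring A does not react through the locked chair, the hydroxyl protons may cause over-reduction of the C2 carbonyl, and the nearby C9 alkoxide may add to C4 in a conjugate manner. The fallback sets out from 24 and returns at 25. Homogeneous hydrogenation of the enone with [Ir(cod)(PCy3)(py)]PF6 and H2 in CH2Cl2 is directed by the 9α-hydroxyl, which lies over the α face of C3=C4 and should deliver hydrogen to that face; no new compound arises (F0).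

3. Step 18 (C9 acylation). The axial, inward-pointing 9α-hydroxyl may acylate so slowly that base-mediated migration of the tigloyl group from O8 to O9 and scrambling of the two esters compete. The fallback sets out from 25 and returns at 27. Selective silylation of the equatorial hydroxyl (TESCl, imidazole, DMF, 0 °C) gives the 8-O-triethylsilyl ether F4. Acylation of O9 with 3-methylbut-2-enoyl chloride, pyridine and DMAP, now with heating and no migrating ester nearby, gives the silylated 9-senecioate F5. HF·pyridine in THF at 0 °C frees O8 to give the hydroxy senecioate F6, which is acylated at once with tigloyl chloride, pyridine and DMAP at −20 °C to give 27.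

**Further compounds**

F1 | step 10 | trimethylsilyl enol ether (C7=C8) of 18 | CC(C)(O[Si](CC)(CC)CC)C=1C[C@@]2(C)[C@H](C[C@H](O[Si](c3ccccc3)(c3ccccc3)C(C)(C)C)C=C2C)C(OC)(OC)C=1O[Si](C)(C)C
F2 | step 10 | 2β-(tert-butyldiphenylsilyloxy)-9,9-dimethoxy-11-(triethylsilyloxy)-10βH-eremophila-3,6-dien-8-one | CC(C)(O[Si](CC)(CC)CC)C1=C[C@@]2(C)[C@H](C[C@H](O[Si](c3ccccc3)(c3ccccc3)C(C)(C)C)C=C2C)C(OC)(OC)C1=O
F3 | step 10 | 2β-(tert-butyldiphenylsilyloxy)-9,9-dimethoxy-11-(triethylsilyloxy)-10βH-eremophila-3,6-dien-8α-ol | CC(C)(O[Si](CC)(CC)CC)C1=C[C@@]2(C)[C@H](C[C@H](O[Si](c3ccccc3)(c3ccccc3)C(C)(C)C)C=C2C)C(OC)(OC)[C@@H]1O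
F0 | step 16 | none | none
F4 | step 18 | 9α,11-dihydroxy-8α-(triethylsilyloxy)-7αH,10βH-eremophilan-2-one | CC(C)(O)[C@H]1C[C@@]2(C)[C@H](CC(=O)C[C@@H]2C)[C@H](O)[C@@H]1O[Si](CC)(CC)CC
F5 | step 18 | 11-hydroxy-9α-senecioyloxy-8α-(triethylsilyloxy)-7αH,10βH-eremophilan-2-one | CC(C)(O)[C@H]1C[C@@]2(C)[C@H](CC(=O)C[C@@H]2C)[C@H](OC(=O)C=C(C)C)[C@@H]1O[Si](CC)(CC)CC
F6 | step 18 | 8α,11-dihydroxy-9α-senecioyloxy-7αH,10βH-eremophilan-2-one | CC(C)(O)[C@H]1C[C@@]2(C)[C@H](CC(=O)C[C@@H]2C)[C@H](OC(=O)C=C(C)C)[C@@H]1O
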